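Cyclohexane ring numbering: C1 (quaternary, Me and CH2OAr), C2 (CHMe), C3 and C4 (CH2), C5 (C=CMe2), C6 (CH carrying the propanal chain). The route rests on disconnecting C3–C4 and C5–C6: the C4–C5 unit with its exocyclic isopropylidene is a masked 1,1-dimethylallene. The key step is an enantioselective Diels–Alder reaction of a 2-silyloxy diene (C3=C2–C1=C6, ketone oxidation level at C2) with strained 4,4-dimethyl-3-methylideneoxetan-2-one; it forms both bonds and the C6 stereocentre in one operation, and thermal loss of CO2 then unveils the C5 isopropylidene. The silyl enol ether left at C1–C2 is used to set C1 by hydroxymethylation and C2 by silicon-tethered radical methyl delivery.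

Key step: step 6

Assumption: the (S)-configured oxazaborolidinium catalyst is taken to deliver the (5R) adduct 11; the facial sense is unproven for this dienophile, and if it is opposite the enantiomeric catalyst is used with nothing else changed.

Step 1
Reactants: 1 methyl 3-(dimethylamino)propanoate; 2 acetone
Product: 3 methyl 2-[(dimethylamino)methyl]-3-hydroxy-3-methylbutanoate (racemic)
Conditions: LiN(iPr)2, THF, −78 °C; then 2, −78 °C; then H2O
Reagents that add atoms: none
Why: Aldol addition of the lithium enolate of the β-amino ester to acetone (the enolate does not expel the amine at −78 °C); the new stereocentre forms racemic and is removed in step 2.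

Step 2
Reactants: 3 methyl 2-[(dimethylamino)methyl]-3-hydroxy-3-methylbutanoate
Product: 5 3-hydroxy-3-methyl-2-methylidenebutanoic acid, via ammonium iodide 4 (not isolated)
Conditions: MeI, MeOH, rt; then LiOH, THF/H2O, rt; then aq. HCl to pH 2
Reagents that add atoms: lithium hydroxide, [Li+].[OH-]
Why: Exhaustive N-methylation followed by hydroxide-induced E1cB (Hofmann-type) elimination of trimethylamine and ester saponification should give the Baylis–Hillman-type acid in one pot.

Step 3
Reactants: 5 3-hydroxy-3-methyl-2-methylidenebutanoic acid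
Product: 6 4,4-dimethyl-3-methylideneoxetan-2-one
Conditions: PhSO2Cl, pyridine, 0 °C
Reagents that add atoms: none
Why: β-Lactonisation by carboxyl activation: the mixed carboxylic–sulfonic anhydride is attacked by the tertiary hydroxyl group, a known way to α-methylene-β-lactones.

Step 4
Reactants: 7 pent-4-enal; 8 3-(triphenyl-λ5-phosphanylidene)butan-2-one
Product: 9 (3E)-3-methylocta-3,7-dien-2-one
Conditions: toluene, 90 °C
Reagents that add atoms: none
Why: Wittig olefination with a stabilised α-branched keto ylide, which should give the (E)-trisubstituted enone.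

Step 5
Reactants: 9 (3E)-3-methylocta-3,7-dien-2-one
Product: 10 tert-butyl(dimethyl){[(3E)-3-methylocta-1,3,7-trien-2-yl]oxy}silane
Conditions: LiN(iPr)2, THF, −78 °C; then TBSOTf, −78 to 0 °C
Reagents that add atoms: tert-butyldimethylsilyl trifluoromethanesulfonate, CC(C)(C)[Si](C)(C)OS(=O)(=O)C(F)(F)F
Why: Kinetic α′-deprotonation of the enone at the acetyl methyl group (cross-conjugated lithium dienolate) and O-silylation give the 2-silyloxy diene with the (E) geometry untouched.

Step 6
Reactants: 10 tert-butyl(dimethyl){[(3E)-3-methylocta-1,3,7-trien-2-yl]oxy}silane; 6 4,4-dimethyl-3-methylideneoxetan-2-one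
Product: 11 (4S,5R)-5-(but-3-en-1-yl)-7-{[tert-butyl(dimethyl)silyl]oxy}-3,3,6-trimethyl-2-oxaspiro[3.5]non-6-en-1-one
Conditions: (S)-1-(2-methylphenyl)-3,3-diphenyltetrahydro-1H,3H-pyrrolo[1,2-c][1,3,2]oxazaborole (20 mol %), Tf2NH (18 mol %), CH2Cl2, −78 °C
Reagents that add atoms: none
Why: Proposed new method: the cationic oxazaborolidinium Lewis acid binds the lactone carbonyl of strained, s-cis-locked 6 and lowers its LUMO, so that the nucleophilic CH2 terminus of diene 10 bonds to the methylidene carbon and the alkyl-substituted diene terminus to the lactone α-carbon in an asynchronous Diels–Alder reaction that makes both ring bonds in one operation. The closest known reactions are oxazaborolidinium-catalysed Diels–Alder reactions of 2-silyloxy dienes with acrylate esters and the thermal Diels–Alder reactions of α-methylene-β-lactones as allene equivalents; enantioselective catalysis has not been shown for this dienophile class. The six-membered ring closes by suprafacial [4+2] cycloaddition and creates a spiro junction at the lactone α-carbon. The C5 stereocentre (butenyl-bearing carbon) follows from the fixed (E) diene geometry and from the catalyst, whose aryl groups shield one face of the bound dienophile; the spiro centre C4 follows from the carbonyl-endo transition state and is erased in step 7. The step needs regioselectivity, which the 2-silyloxy group (para rule) and the terminal alkyl group (ortho rule) secure by directing the same way, and chemoselectivity, which is secured because the isolated vinyl group is neither a diene nor activated.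

Step 7
Reactants: 11 (4S,5R)-5-(but-3-en-1-yl)-7-{[tert-butyl(dimethyl)silyl]oxy}-3,3,6-trimethyl-2-oxaspiro[3.5]non-6-en-1-one
Product: 12 tert-butyl{[(3S)-3-(but-3-en-1-yl)-2-methyl-4-(propan-2-ylidene)cyclohex-1-en-1-yl]oxy}dimethylsilane
Conditions: toluene, 150 °C, sealed tube
Reagents that add atoms: none
Why: Thermal [2+2] cycloreversion (decarboxylation) of the β-lactone, which places the tetrasubstituted exocyclic double bond exactly at the former spiro carbon and erases that stereocentre.

Step 8
Reactants: 12 tert-butyl{[(3S)-3-(but-3-en-1-yl)-2-methyl-4-(propan-2-ylidene)cyclohex-1-en-1-yl]oxy}dimethylsilane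
Product: 13 (2S,3S)-3-(but-3-en-1-yl)-2-(hydroxymethyl)-2-methyl-4-(propan-2-ylidene)cyclohexan-1-one
Conditions: 37% aq. HCHO, Sc(OTf)3 (10 mol %), THF, rt
Reagents that add atoms: formaldehyde, C=O
Why: Mukaiyama aldol hydroxymethylation of the tetrasubstituted silyl enol ether in aqueous medium; the neighbouring butenyl group is held pseudoaxial by allylic strain with the enol methyl group and the isopropylidene, so formaldehyde should add to the opposite face and the quaternary centre forms with CH2OH trans to butenyl.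

Step 9
Reactants: 13 (2S,3S)-3-(but-3-en-1-yl)-2-(hydroxymethyl)-2-methyl-4-(propan-2-ylidene)cyclohexan-1-one
Product: 14 N'-[(1E,2R,3S)-3-(but-3-en-1-yl)-2-(hydroxymethyl)-2-methyl-4-(propan-2-ylidene)cyclohexylidene]-4-methylbenzenesulfonohydrazide
Conditions: TsNHNH2, MeOH, 50 °C
Reagents that add atoms: 4-methylbenzenesulfonohydrazide, Cc1ccc(cc1)S(=O)(=O)NN
Why: Condensation of the ketone with the sulfonyl hydrazide to the tosylhydrazone, expected as the (E) isomer with the NHTs group on the side of the ring CH2.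

Step 10
Reactants: 14 N'-[(1E,2R,3S)-3-(but-3-en-1-yl)-2-(hydroxymethyl)-2-methyl-4-(propan-2-ylidene)cyclohexylidene]-4-methylbenzenesulfonohydrazide
Product: 15 [(1S,6S)-6-(but-3-en-1-yl)-1-methyl-5-(propan-2-ylidene)cyclohex-2-en-1-yl]methanol
Conditions: n-BuLi (3.1 equiv), THF, −78 to 0 °C; then H2O
Reagents that add atoms: none
Why: Shapiro reaction: the only α-hydrogens are on the ring CH2, so the vinyllithium and, after protonation, the C2=C3 alkene form regiospecifically without touching the stereocentres.

Step 11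
Reactants: 15 [(1S,6S)-6-(but-3-en-1-yl)-1-methyl-5-(propan-2-ylidene)cyclohex-2-en-1-yl]methanol
Product: 17 (4aS,8S,8aR)-8-(but-3-en-1-yl)-3,3,8a-trimethyl-7-(propan-2-ylidene)-3,4,4a,5,6,7,8,8a-octahydro-1H-2,3-benzoxasiline, via bromomethylsilyl ether 16 (not isolated)
Conditions: BrCH2SiMe2Cl, Et3N, CH2Cl2, 0 °C; then Bu3SnH (slow addition), AIBN, benzene, 80 °C
Reagents that add atoms: (bromomethyl)chlorodimethylsilane, BrC[Si](C)(C)Cl
Why: Silylation of the neopentyl alcohol and silicon-tethered 6-exo-trig radical cyclisation; the α-silyl radical can reach C2 of the ring alkene only from the face of the CH2O tether, so the new C–C bond is cis to CH2O (cis-fused siloxane), and the C3 radical is reduced by Bu3SnH.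

Step 12
Reactants: 17 (4aS,8S,8aR)-8-(but-3-en-1-yl)-3,3,8a-trimethyl-7-(propan-2-ylidene)-3,4,4a,5,6,7,8,8a-octahydro-1H-2,3-benzoxasiline
Product: 18 [(1S,2S,6S)-6-(but-3-en-1-yl)-1,2-dimethyl-5-(propan-2-ylidene)cyclohexyl]methanol
Conditions: Bu4NF, DMF, 75 °C
Reagents that add atoms: none
Why: Fluoride-induced protodesilylation of the cyclic alkoxysilane cleaves the ring C–Si bond with protonation, which turns CH2Si into the C2 methyl group (cis to CH2OH) and frees the primary alcohol.

Step 13
Reactants: 18 [(1S,2S,6S)-6-(but-3-en-1-yl)-1,2-dimethyl-5-(propan-2-ylidene)cyclohexyl]methanol; 19 isofraxidin (7-hydroxy-6,8-dimethoxy-2H-chromen-2-one)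
Product: 20 7-{[(1S,2S,6S)-6-(but-3-en-1-yl)-1,2-dimethyl-5-(propan-2-ylidene)cyclohexyl]methoxy}-6,8-dimethoxy-2H-chromen-2-one
Conditions: Bu3P=CHCN, toluene, 100 °C
Reagents that add atoms: none
Why: Mitsunobu-type etherification: the acidic phenol displaces the alkoxyphosphonium group at the primary CH2, and no stereocentre is touched.

Step 14
Reactants: 20 7-{[(1S,2S,6S)-6-(but-3-en-1-yl)-1,2-dimethyl-5-(propan-2-ylidene)cyclohexyl]methoxy}-6,8-dimethoxy-2H-chromen-2-one
Product: 21 3-[(1S,2S,3S)-2-{[(6,8-dimethoxy-2-oxo-2H-chromen-7-yl)oxy]methyl}-2,3-dimethyl-6-(propan-2-ylidene)cyclohexyl]propanal (target)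
Conditions: OsO4 (2 mol %), NaIO4, 2,6-lutidine, dioxane/H2O, rt
Reagents that add atoms: osmium tetroxide, O=[Os](=O)(=O)=O; sodium periodate, [Na+].[O-]I(=O)(=O)=O
Why: Lemieux–Johnson oxidative cleavage (dihydroxylation then periodate glycol cleavage); the monosubstituted terminal alkene should be osmylated much faster than the hindered tetrasubstituted alkene or the electron-poor coumarin C3=C4 bond, and the lutidine buffer guards the product against acid-promoted carbonyl-ene cyclisation.

Compound list
1 | methyl 3-(dimethylamino)propanoate | COC(=O)CCN(C)C | starting material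
2 | acetone | CC(C)=O | starting material
3 | methyl 2-[(dimethylamino)methyl]-3-hydroxy-3-methylbutanoate (racemic) | COC(=O)C(CN(C)C)C(C)(C)O | intermediate
4 | [3-hydroxy-2-(methoxycarbonyl)-3-methylbutyl]trimethylammonium iodide (racemic) | COC(=O)C(C[N+](C)(C)C)C(C)(C)O.[I-] | intermediate
5 | 3-hydroxy-3-methyl-2-methylidenebutanoic acid | C=C(C(=O)O)C(C)(C)O | intermediate
6 | 4,4-dimethyl-3-methylideneoxetan-2-one | C=C1C(=O)OC1(C)C | intermediate
7 | pent-4-enal | C=CCCC=O | starting material
8 | 3-(triphenyl-λ5-phosphanylidene)butan-2-one | CC(=O)C(C)=P(c1ccccc1)(c1ccccc1)c1ccccc1 | starting material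
9 | (3E)-3-methylocta-3,7-dien-2-one | CC(=O)/C(C)=C/CCC=C | intermediate
10 | tert-butyl(dimethyl){[(3E)-3-methylocta-1,3,7-trien-2-yl]oxy}silane | C=C(O[Si](C)(C)C(C)(C)C)/C(C)=C/CCC=C | intermediate
11 | (4S,5R)-5-(but-3-en-1-yl)-7-{[tert-butyl(dimethyl)silyl]oxy}-3,3,6-trimethyl-2-oxaspiro[3.5]non-6-en-1-one | CC1=C(O[Si](C)(C)C(C)(C)C)CC[C@]2(C(=O)OC2(C)C)[C@@H]1CCC=C | intermediate
12 | tert-butyl{[(3S)-3-(but-3-en-1-yl)-2-methyl-4-(propan-2-ylidene)cyclohex-1-en-1-yl]oxy}dimethylsilane | CC1=C(O[Si](C)(C)C(C)(C)C)CCC(=C(C)C)[C@@H]1CCC=C | intermediate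
13 | (2S,3S)-3-(but-3-en-1-yl)-2-(hydroxymethyl)-2-methyl-4-(propan-2-ylidene)cyclohexan-1-one | OC[C@@]1(C)C(=O)CCC(=C(C)C)[C@@H]1CCC=C | intermediate
14 | N'-[(1E,2R,3S)-3-(but-3-en-1-yl)-2-(hydroxymethyl)-2-methyl-4-(propan-2-ylidene)cyclohexylidene]-4-methylbenzenesulfonohydrazide | OC[C@@]1(C)/C(=N/NS(=O)(=O)c2ccc(C)cc2)CCC(=C(C)C)[C@@H]1CCC=C | intermediate
15 | [(1S,6S)-6-(but-3-en-1-yl)-1-methyl-5-(propan-2-ylidene)cyclohex-2-en-1-yl]methanol | OC[C@@]1(C)C=CCC(=C(C)C)[C@@H]1CCC=C | intermediate
16 | (bromomethyl){[(1S,6S)-6-(but-3-en-1-yl)-1-methyl-5-(propan-2-ylidene)cyclohex-2-en-1-yl]methoxy}dimethylsilane | BrC[Si](C)(C)OC[C@@]1(C)C=CCC(=C(C)C)[C@@H]1CCC=C | intermediate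
17 | (4aS,8S,8aR)-8-(but-3-en-1-yl)-3,3,8a-trimethyl-7-(propan-2-ylidene)-3,4,4a,5,6,7,8,8a-octahydro-1H-2,3-benzoxasiline (cis-fused) | O1C[C@@]2(C)[C@@H](C[Si]1(C)C)CCC(=C(C)C)[C@@H]2CCC=C | intermediate
18 | [(1S,2S,6S)-6-(but-3-en-1-yl)-1,2-dimethyl-5-(propan-2-ylidene)cyclohexyl]methanol | OC[C@@]1(C)[C@@H](C)CCC(=C(C)C)[C@@H]1CCC=C | intermediate
19 | isofraxidin (7-hydroxy-6,8-dimethoxy-2H-chromen-2-one) | COc1cc2ccc(=O)oc2c(OC)c1O | starting material
20 | 7-{[(1S,2S,6S)-6-(but-3-en-1-yl)-1,2-dimethyl-5-(propan-2-ylidene)cyclohexyl]methoxy}-6,8-dimethoxy-2H-chromen-2-one | COc1cc2ccc(=O)oc2c(OC)c1OC[C@@]1(C)[C@@H](C)CCC(=C(C)C)[C@@H]1CCC=C | intermediate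
21 | 3-[(1S,2S,3S)-2-{[(6,8-dimethoxy-2-oxo-2H-chromen-7-yl)oxy]methyl}-2,3-dimethyl-6-(propan-2-ylidene)cyclohexyl]propanal | COc1cc2ccc(=O)oc2c(OC)c1OC[C@@]1(C)[C@@H](C)CCC(=C(C)C)[C@@H]1CCC=O | target

Total step count: 14. Longest linear sequence: 12 steps (steps 1–3 and 6–14).

Steps most likely to fail

Step 6. The Lewis acid may ionise the tertiary C–O bond of the β-lactone before cycloaddition, or the catalyst may discriminate the two faces of this dienophile poorly. The fallback uses known chemistry and sets out from 10. The same class of oxazaborolidinium catalyst with 2,2,2-trifluoroethyl acrylate, an established dienophile for this catalyst, should give the trifluoroethyl ester adduct F1. Deprotonation with LiN(iPr)2 and addition of acetone, anti to the butenyl group, gives the aldol adduct F2. Hydrolysis with LiOH at 0 °C gives the hydroxy acid F3, and PhSO2Cl in pyridine closes the β-lactone, which comes back to the route at 11.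

Step 11. The α-silyl radical may be reduced before it cyclises, or it may close in the 7-endo mode onto C3, so that the methyl carbon is lost or misplaced. The fallback sets out from 15. O-alkylation with chloromethyl phenyl selenide (NaH, NaI, THF) should give the phenylselanylmethyl ether F4. Bu3SnH and AIBN generate an alkoxymethyl radical that closes 5-exo-trig onto C2 and gives the cis-fused tetrahydrofuran F5. Me2BBr opens this ether at the less hindered CH2, the one on the tertiary carbon and not the neopentyl one, to give the bromo alcohol F6. Reduction of the C–Br bond with Bu3SnH comes back to the route at 18.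

Step 13. Displacement at the neopentyl carbon may be too slow, so that the alkoxyphosphonium intermediate decomposes or rearranges before the hindered phenoxide attacks. The fallback forms the aryl C–O bond instead and sets out from 18 and 19. Tf2O and pyridine convert 19 into the coumarinyl triflate F7. Palladium-catalysed C–O cross-coupling of 18 with F7 ([Pd(allyl)Cl]2, RockPhos, Cs2CO3, toluene, 90 °C) comes back to the route at 20.

Further compounds
F1 | step 6 | 2,2,2-trifluoroethyl (1S,2S)-2-(but-3-en-1-yl)-4-{[tert-butyl(dimethyl)silyl]oxy}-3-methylcyclohex-3-ene-1-carboxylate | CC1=C(O[Si](C)(C)C(C)(C)C)CC[C@H](C(=O)OCC(F)(F)F)[C@@H]1CCC=C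
F2 | step 6 | 2,2,2-trifluoroethyl (1S,2R)-2-(but-3-en-1-yl)-4-{[tert-butyl(dimethyl)silyl]oxy}-1-(2-hydroxypropan-2-yl)-3-methylcyclohex-3-ene-1-carboxylate | CC1=C(O[Si](C)(C)C(C)(C)C)CC[C@@](C(=O)OCC(F)(F)F)(C(C)(C)O)[C@@H]1CCC=C
F3 | step 6 | (1S,2R)-2-(but-3-en-1-yl)-4-{[tert-butyl(dimethyl)silyl]oxy}-1-(2-hydroxypropan-2-yl)-3-methylcyclohex-3-ene-1-carboxylic acid | CC1=C(O[Si](C)(C)C(C)(C)C)CC[C@@](C(=O)O)(C(C)(C)O)[C@@H]1CCC=C
F4 | step 11 | ({[(1S,6S)-6-(but-3-en-1-yl)-1-methyl-5-(propan-2-ylidene)cyclohex-2-en-1-yl]methoxy}methyl)(phenyl)selane | c1ccccc1[Se]COC[C@@]1(C)C=CCC(=C(C)C)[C@@H]1CCC=C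
F5 | step 11 | (3aR,4S,7aS)-4-(but-3-en-1-yl)-3a-methyl-5-(propan-2-ylidene)octahydro-2-benzofuran | O1C[C@@]2(C)[C@@H](C1)CCC(=C(C)C)[C@@H]2CCC=C
F6 | step 11 | [(1R,2S,6S)-2-(bromomethyl)-6-(but-3-en-1-yl)-1-methyl-5-(propan-2-ylidene)cyclohexyl]methanol | OC[C@@]1(C)[C@@H](CBr)CCC(=C(C)C)[C@@H]1CCC=C
F7 | step 13 | 6,8-dimethoxy-2-oxo-2H-chromen-7-yl trifluoromethanesulfonate | COc1cc2ccc(=O)oc2c(OC)c1OS(=O)(=O)C(F)(F)F
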